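The meeting had 4 questions before it, on the open intermediate in 4 new flasks.

| flask | starting material | partner | free catalyst | second catalyst | remark | time |
|---|---|---|---|---|---|---|
| eta | 40 mM | 120 mM | 0.59 mM | 2.1 mM | run made earlier |  |
| alpha | 40 mM | 120 mM | 1.8 mM | 2.1 mM | run made earlier |  |
| beta | 40 mM | 120 mM | 6.4 mM | 2.1 mM | run made earlier |  |
| epsilon | 40 mM | 150 mM | 2 mM | 2.1 mM | run made earlier |  |
| south | 40 mM | 200 mM | 0.50 mM | 2.1 mM |  | 20 min |
| west | 40 mM | 120 mM | 2.0 mM | 2.1 mM |  | 20 min |
| north-east | 40 mM | 60.0 mM | 8.0 mM | 2.1 mM |  | 20 min |
| north | 120 mM | 400 mM | 2.0 mM | 0.50 mM |  | 20 min |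

| run | time / min | open intermediate / % | target / % |
|---|---|---|---|
| eta | 2.00 | 17.5 | 2.7 |
| eta | 5.00 | 33.0 | 2.4 |
| eta | 10.0 | 36.2 | 7.0 |
| eta | 15.0 | 37.0 | 11.5 |
| eta | 20.0 | 35.7 | 17.9 |
| alpha | 4.00 | 46.3 | 6.1 |
| alpha | 8.00 | 46.6 | 9.3 |
| alpha | 12.0 | 42.2 | 13.4 |
| alpha | 15.0 | 40.3 | 16.7 |
| alpha | 20.0 | 37.3 | 20.3 |
| beta | 4.00 | 50.4 | 4.7 |
| beta | 8.00 | 46.8 | 9.9 |
| beta | 12.0 | 43.1 | 14.3 |
| beta | 15.0 | 39.1 | 18.0 |
| beta | 20.0 | 38.0 | 24.2 |
| epsilon | 1.50 | 35.0 | 1.5 |
| epsilon | 3.00 | 45.6 | 1.1 |
| epsilon | 6.00 | 48.6 | 6.6 |
| epsilon | 10.0 | 43.4 | 11.8 |
| epsilon | 20.0 | 35.0 | 26.9 |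

(scatter of a reading: 1 percentage point)

- no earlier run changes the charge of second catalyst; that part of a forecast is a guess

* the flasks put in order of amount of open intermediate, in percent of the starting material charged, best first, at 20 min (south / west / north-east / north)
* the same order at 4.0 min (south / west / north-east / north)
* the amount of open intermediate, in percent of the starting material charged of the flask you put first, at 20 min
* the amount of open intermediate, in percent of the starting material charged of the flask you put last, at 20 min

The first speaker proposed keeping the balance of the starting material, the limiting reagent here, since its charge stands below the partner's in south, west and north-east at 40 mM and in north. She pointed out that open intermediate and target together read 61.9 % at the end of the epsilon run, but 53.6 % at the end of the eta run, which had 0.59 mM of free catalyst. The question, she said, is how that sum divides.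

The epsilon run gives 18.3 M⁻¹ min⁻¹ for what she called the drain number, target over open intermediate at the last reading, divided by the time and by the second catalyst charged. This is a reading, and its proportion to second catalyst is a guess, because no earlier run varies that charge. Multiplying the number by second catalyst and time gives the ratio of target to open intermediate, so open intermediate is the sum divided by one plus that ratio. That ratio, she said, is the thing to watch.

For north, with the epsilon sum, the ratio is 0.183, which gives her 52.3 %, though the number was read at 150 mM of partner and north holds 400 mM. For south, with the eta sum, the ratio is 0.769, which gives 30.3 %. For north-east, with 60.0 mM of partner, she used the number of the alpha run, read at 120 mM, which is 13.0 M⁻¹ min⁻¹, and with the epsilon sum reached 40.1 %. West, charged with 2.0 mM of free catalyst beside the alpha run's 1.8 mM and with the same partner, she set at that run's last reading, 37.3 %. She therefore placed north above north-east, north-east above west, and south last.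

The forecaster disagreed on first place, reporting north-east > north > west > south at 20 min and north-east > north > west > south at 4.0 min, with 43.5 % (range 41 % to 46.5 %) for the first flask and 31.5 % (28.5 % to 34.5 %) for the last. The forecaster had north near 40 and assumed the drain “first order in second catalyst, which is a guess”.

The flasks gave north > north-east > west > south at 20 min and north-east > north > west > south at 4.0 min, with 45.7 % first and 32.0 % last.

    second catalyst + open intermediate ⇌ catalyst intermediate (K = 22.0 M⁻¹, k = 28.0 M⁻¹ min⁻¹)
    partner + catalyst intermediate → second catalyst + target (k = 13.0 M⁻¹ min⁻¹)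
    starting material + free catalyst ⇌ free catalyst + open intermediate (K = 1.60, k = 200 M⁻¹ min⁻¹)
    starting material ⇌ dormant form (K = 0.600, k = 0.0730 min⁻¹)

North gave a drain number of 18.0 M⁻¹ min⁻¹, beside the 18.3 M⁻¹ min⁻¹ carried in, but its sum was 53.9 %, lower than the 61.9 % she had used. The neighbouring flask is south with 3.6 mM of second catalyst. The same reckoning takes south's sum, 52.1 %, and a ratio of 1.32, which gives 22.5 % open intermediate and 29.6 % target. That neighbouring flask gave 24.9 % open intermediate and 30.1 % target.

The numbers in the tables are calculated for an exercise; noise was put on by code.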